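**Retrosynthetic overview**
1. Both amide bonds are cut last: target ⇒ (2R,3R)-diacid (the 8–5′ dehydrodimer of p-coumaric acid) + two molecules of agmatine, with no guanidine protection.
2. The cinnamoyl arm is cut at the aryl–vinyl bond (Heck) ⇒ a 5-bromo-2-aryl-2,3-dihydrobenzofuran-3-carboxylate + ethyl acrylate.
3. Key step, the C2–aryl bond: enantioselective dearomative 1,4-arylation of the aromatic furan ring of ethyl 5-bromobenzofuran-3-carboxylate with a 4-oxyphenylboronic acid (C2 set by the catalyst, C3 by equilibration to trans).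
4. The benzofuran ester comes in one step from 5-bromosalicylaldehyde and ethyl diazoacetate.
5. Ring order: both benzene rings are bought; the furan ring is closed first as a flat aromatic ring (step 1) and then dearomatised to the dihydrofuran (step 2).

Target configuration: (2R,3R), trans, E-alkene.

Assumption: the target is drawn as its neutral free base (it is handled as a bis-guanidinium salt and set free on isolation), and the ligand enantiomer in step 2 is chosen by analogy with the face selectivity of known rhodium/diene 1,4-arylations; if the first run gives the (2S) series, the mirror-image ligand is used.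

Step 1
Reactants: 1 5-bromo-2-hydroxybenzaldehyde; 2 ethyl diazoacetate
Product: 4 ethyl 5-bromo-1-benzofuran-3-carboxylate, via hemiacetal 3 (not isolated)
Conditions: HBF4·OEt2 (10 mol%), CH2Cl2, rt; then conc. H2SO4, rt
Reagents that add atoms: none
Why: Brønsted-acid-catalysed addition of the diazoester to the aldehyde with loss of N2 and 1,2-aryl shift gives the α-formyl arylacetate, which closes to hemiacetal 3 and is dehydrated by H2SO4 to the aromatic furan (aldehyde–diazoacetate homologation followed by cyclodehydration); no stereocentre is formed.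

Step 2
Reactants: 4 ethyl 5-bromo-1-benzofuran-3-carboxylate; 5 [4-(oxan-2-yloxy)phenyl]boronic acid
Product: 7 ethyl (2R,3R)-5-bromo-2-[4-(oxan-2-yloxy)phenyl]-2,3-dihydro-1-benzofuran-3-carboxylate, via cis ester 6 (not isolated)
Conditions: [RhCl(C2H4)2]2 (2.5 mol%), (S,S)-Ph-bod* [(1S,4S)-2,5-diphenylbicyclo[2.2.2]octa-2,5-diene, 5.5 mol%], KOH (0.3 equiv), 5 (3 equiv), 1,4-dioxane/H2O (10:1), 60 °C; then DBU (0.3 equiv), CH2Cl2, rt
Reagents that add atoms: none
Why: Proposed new method: transmetalation of the boronic acid to the chiral monovalent rhodium hydroxide gives an aryl–rhodium species that adds syn across C2=C3 of 4 with the aryl at C2, since C2 is β to the ester and the furan ring of a benzofuran has little aromatic stabilisation (it reacts as a β-aryloxy acrylate); the C3-bound rhodium relaxes to the oxa-π-allyl enolate (β-oxygen elimination is disfavoured because the ring C2–O bond cannot become syn-coplanar with C3–Rh) and water protonates it and regenerates Rh–OH; the diene ligand directs the aryl to the α-si face, setting C2 as R, protonation anti to the new aryl gives mainly cis ester 6, and DBU equilibrates C3 to the more stable trans (2R,3R) ester 7 without touching C2, because ring opening from the C3 enolate is the reverse of a disfavoured 5-endo closure; the closest known reaction type is the Hayashi–Miyaura asymmetric 1,4-arylation of coumarins, chromones and 1-nitrocyclohexene (cis product epimerised to trans) and the rhodium-catalysed dearomative arylation of nicotinate-derived pyridinium salts.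

Step 3
Reactants: 7 ethyl (2R,3R)-5-bromo-2-[4-(oxan-2-yloxy)phenyl]-2,3-dihydro-1-benzofuran-3-carboxylate; 8 ethyl acrylate
Product: 9 ethyl (2R,3R)-5-[(E)-3-ethoxy-3-oxoprop-1-en-1-yl]-2-[4-(oxan-2-yloxy)phenyl]-2,3-dihydro-1-benzofuran-3-carboxylate
Conditions: Pd(OAc)2 (5 mol%), P(o-tol)3 (10 mol%), Et3N (3 equiv), DMF, 100 °C
Reagents that add atoms: none
Why: Mizoroki–Heck reaction, in which oxidative addition of zerovalent palladium into the aryl bromide, syn-insertion of the acrylate and syn-β-hydride elimination give the E-cinnamate, while C2 and C3 are untouched (C3 is already in its thermodynamic trans arrangement and the acetal is stable to amine base).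

Step 4
Reactants: 9 ethyl (2R,3R)-5-[(E)-3-ethoxy-3-oxoprop-1-en-1-yl]-2-[4-(oxan-2-yloxy)phenyl]-2,3-dihydro-1-benzofuran-3-carboxylate
Product: 12 (2R,3R)-5-[(E)-2-carboxyethenyl]-2-(4-hydroxyphenyl)-2,3-dihydro-1-benzofuran-3-carboxylic acid, via dilithium dicarboxylate 10 (not isolated), via THP-protected diacid 11 (not isolated)
Conditions: LiOH·H2O (5 equiv), THF/H2O (2:1), 40 °C; then 2 M HCl to pH 1, rt
Reagents that add atoms: lithium hydroxide, [Li+].[OH-]
Why: Saponification of both ethyl esters followed by acid-catalysed hydrolysis of the aryl THP acetal; the phenol stays masked during the basic stage so no quinone-methide ring opening can occur, C3 is already trans (thermodynamic) so enolisation is harmless, and dilute acid at rt leaves the benzylic C2–O bond intact.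

Step 5
Reactants: 12 (2R,3R)-5-[(E)-2-carboxyethenyl]-2-(4-hydroxyphenyl)-2,3-dihydro-1-benzofuran-3-carboxylic acid; 13 agmatine sulfate
Product: 15 (2R,3R)-N-(4-carbamimidamidobutyl)-5-[(E)-3-[(4-carbamimidamidobutyl)amino]-3-oxoprop-1-en-1-yl]-2-(4-hydroxyphenyl)-2,3-dihydro-1-benzofuran-3-carboxamide, via bis-NHS ester 14 (not isolated)
Conditions: DIC (2.2 equiv), N-hydroxysuccinimide (2.2 equiv), DMF, 0 °C to rt; then 13 (3 equiv in all), NaHCO3 (8 equiv), DMF/H2O (1:1), rt
Reagents that add atoms: agmatine sulfate (second equivalent of 13), NC(N)=NCCCCN.OS(O)(=O)=O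
Why: Carbodiimide/N-hydroxysuccinimide active-ester amidation, in which both acids become NHS esters (14) and each is then attacked by the primary amine of one molecule of agmatine, so that two molecules of 13 are built into the product, because in bicarbonate buffer the guanidine stays protonated and the phenol is a much weaker nucleophile; no stereocentre is touched.

**Compound list**
1 | 5-bromo-2-hydroxybenzaldehyde (5-bromosalicylaldehyde) | O=Cc1cc(Br)ccc1O | starting material
2 | ethyl diazoacetate | CCOC(=O)C=[N+]=[N-] | starting material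
3 | ethyl 5-bromo-2-hydroxy-2,3-dihydro-1-benzofuran-3-carboxylate (cyclic hemiacetal, racemic diastereomer mixture) | CCOC(=O)C1C(O)Oc2ccc(Br)cc12 | intermediate
4 | ethyl 5-bromo-1-benzofuran-3-carboxylate | CCOC(=O)c1coc2ccc(Br)cc12 | intermediate
5 | [4-(oxan-2-yloxy)phenyl]boronic acid (racemic at the acetal carbon) | OB(O)c1ccc(OC2CCCCO2)cc1 | starting material
6 | ethyl (2R,3S)-5-bromo-2-[4-(oxan-2-yloxy)phenyl]-2,3-dihydro-1-benzofuran-3-carboxylate (cis; both THP epimers) | Brc1ccc2c(c1)[C@H](C(=O)OCC)[C@H](c1ccc(OC3CCCCO3)cc1)O2 | intermediate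
7 | ethyl (2R,3R)-5-bromo-2-[4-(oxan-2-yloxy)phenyl]-2,3-dihydro-1-benzofuran-3-carboxylate (trans; both THP epimers) | Brc1ccc2c(c1)[C@@H](C(=O)OCC)[C@H](c1ccc(OC3CCCCO3)cc1)O2 | intermediate
8 | ethyl acrylate | C=CC(=O)OCC | starting material
9 | ethyl (2R,3R)-5-[(E)-3-ethoxy-3-oxoprop-1-en-1-yl]-2-[4-(oxan-2-yloxy)phenyl]-2,3-dihydro-1-benzofuran-3-carboxylate | CCOC(=O)/C=C/c1ccc2c(c1)[C@@H](C(=O)OCC)[C@H](c1ccc(OC3CCCCO3)cc1)O2 | intermediate
10 | dilithium (2R,3R)-5-[(E)-2-carboxylatoethenyl]-2-[4-(oxan-2-yloxy)phenyl]-2,3-dihydro-1-benzofuran-3-carboxylate | [Li+].[Li+].[O-]C(=O)/C=C/c1ccc2c(c1)[C@@H](C([O-])=O)[C@H](c1ccc(OC3CCCCO3)cc1)O2 | intermediate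
11 | (2R,3R)-5-[(E)-2-carboxyethenyl]-2-[4-(oxan-2-yloxy)phenyl]-2,3-dihydro-1-benzofuran-3-carboxylic acid | OC(=O)/C=C/c1ccc2c(c1)[C@@H](C(O)=O)[C@H](c1ccc(OC3CCCCO3)cc1)O2 | intermediate
12 | (2R,3R)-5-[(E)-2-carboxyethenyl]-2-(4-hydroxyphenyl)-2,3-dihydro-1-benzofuran-3-carboxylic acid | OC(=O)/C=C/c1ccc2c(c1)[C@@H](C(O)=O)[C@H](c1ccc(O)cc1)O2 | intermediate
13 | agmatine sulfate [1-(4-aminobutyl)guanidine, 1:1 salt with sulfuric acid] | NC(N)=NCCCCN.OS(O)(=O)=O | starting material
14 | bis(2,5-dioxopyrrolidin-1-yl) ester of 12 (bis-NHS ester, 2R,3R) | O=C1CCC(=O)N1OC(=O)/C=C/c1ccc2c(c1)[C@@H](C(=O)ON1C(=O)CCC1=O)[C@H](c1ccc(O)cc1)O2 | intermediate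
15 | (2R,3R)-N-(4-carbamimidamidobutyl)-5-[(E)-3-[(4-carbamimidamidobutyl)amino]-3-oxoprop-1-en-1-yl]-2-(4-hydroxyphenyl)-2,3-dihydro-1-benzofuran-3-carboxamide (CNP0497893.1) | NC(N)=NCCCCNC(=O)/C=C/c1ccc2c(c1)[C@@H](C(=O)NCCCCN=C(N)N)[C@H](c1ccc(O)cc1)O2 | target

**Step count**
Total steps: 5. Longest linear sequence: 5 (1 → 4 → 7 → 9 → 12 → 15).

**Three steps most likely to fail, with fallbacks**

Step 2 is the main risk. The benzofuran ester is an aromatic, α-substituted acceptor, so insertion may be slower than protodeboronation of 5, and the enantioselectivity and its sense are untested on this substrate class. The fallback gives up the dearomative arylation in favour of an oxidative phenol coupling with resolution. It sets out from 8, which is coupled with 4-iodophenol (Pd(OAc)2, Et3N, DMF, 80 °C) to give ethyl (2E)-3-(4-hydroxyphenyl)prop-2-enoate F1. Oxidative dimerisation of this ester with Ag2O (benzene/acetone, rt) gives racemic trans ethyl 5-[(E)-3-ethoxy-3-oxoprop-1-en-1-yl]-2-(4-hydroxyphenyl)-2,3-dihydro-1-benzofuran-3-carboxylate F2. Preparative chiral HPLC on an amylose tris(3,5-dimethylphenylcarbamate) phase gives the (2R,3R)-enantiomer, ethyl (2R,3R)-5-[(E)-3-ethoxy-3-oxoprop-1-en-1-yl]-2-(4-hydroxyphenyl)-2,3-dihydro-1-benzofuran-3-carboxylate F3, and the (2S,3S)-enantiomer is discarded. Non-basic ester cleavage with Me3SnOH (ClCH2CH2Cl, 80 °C, then dilute HCl), chosen because the phenol is free here, brings the route back at 12.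

Step 5 is the second risk. Agmatine sulfate dissolves poorly in organic media, the NHS esters may hydrolyse before they are aminolysed, and the very polar product is hard to purify. The fallback masks the guanidines and works in organic solvent. It sets out from 12, which is coupled with two equivalents of commercial N,N′-di-Boc-agmatine (EDC·HCl, HOBt, iPr2NEt, DMF, rt) to give the tetra-Boc derivative of the target, (2R,3R)-N-[4-[N′,N″-bis(tert-butoxycarbonyl)carbamimidamido]butyl]-5-[(E)-3-[[4-[N′,N″-bis(tert-butoxycarbonyl)carbamimidamido]butyl]amino]-3-oxoprop-1-en-1-yl]-2-(4-hydroxyphenyl)-2,3-dihydro-1-benzofuran-3-carboxamide F4. This is purified on silica and deprotected with TFA/CH2Cl2 in the presence of iPr3SiH, returning to the route at 15.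

Step 4 is the third risk. The C3 ester is hindered, and forcing hydroxide could open the dihydrofuran by β-elimination of the aryloxide. The fallback avoids the diacid altogether. It sets out from 9, whose two esters are converted directly to amides with the aluminium amide made from tert-butyl N-(4-aminobutyl)carbamate and AlMe3 (toluene, 60 °C). This gives (2R,3R)-N-[4-(tert-butoxycarbonylamino)butyl]-5-[(E)-3-[[4-(tert-butoxycarbonylamino)butyl]amino]-3-oxoprop-1-en-1-yl]-2-[4-(oxan-2-yloxy)phenyl]-2,3-dihydro-1-benzofuran-3-carboxamide F5. TFA/CH2Cl2/H2O removes both Boc groups and the THP group to give (2R,3R)-N-(4-aminobutyl)-5-[(E)-3-[(4-aminobutyl)amino]-3-oxoprop-1-en-1-yl]-2-(4-hydroxyphenyl)-2,3-dihydro-1-benzofuran-3-carboxamide F6. Both primary amines are then guanidinylated with 1H-pyrazole-1-carboxamidine hydrochloride (iPr2NEt, DMF, rt), returning to the route at 15.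

**Further compounds**
F1 | step 2 | ethyl (2E)-3-(4-hydroxyphenyl)prop-2-enoate | CCOC(=O)/C=C/c1ccc(O)cc1
F2 | step 2 | racemic trans ethyl 5-[(E)-3-ethoxy-3-oxoprop-1-en-1-yl]-2-(4-hydroxyphenyl)-2,3-dihydro-1-benzofuran-3-carboxylate (1:1 mixture of the 2R,3R and 2S,3S enantiomers) | CCOC(=O)/C=C/c1ccc2c(c1)[C@@H](C(=O)OCC)[C@H](c1ccc(O)cc1)O2.CCOC(=O)/C=C/c1ccc2c(c1)[C@H](C(=O)OCC)[C@@H](c1ccc(O)cc1)O2
F3 | step 2 | ethyl (2R,3R)-5-[(E)-3-ethoxy-3-oxoprop-1-en-1-yl]-2-(4-hydroxyphenyl)-2,3-dihydro-1-benzofuran-3-carboxylate | CCOC(=O)/C=C/c1ccc2c(c1)[C@@H](C(=O)OCC)[C@H](c1ccc(O)cc1)O2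
F4 | step 5 | (2R,3R)-N-[4-[N′,N″-bis(tert-butoxycarbonyl)carbamimidamido]butyl]-5-[(E)-3-[[4-[N′,N″-bis(tert-butoxycarbonyl)carbamimidamido]butyl]amino]-3-oxoprop-1-en-1-yl]-2-(4-hydroxyphenyl)-2,3-dihydro-1-benzofuran-3-carboxamide | CC(C)(C)OC(=O)NC(=NC(=O)OC(C)(C)C)NCCCCNC(=O)/C=C/c1ccc2c(c1)[C@@H](C(=O)NCCCCNC(NC(=O)OC(C)(C)C)=NC(=O)OC(C)(C)C)[C@H](c1ccc(O)cc1)O2
F5 | step 4 | (2R,3R)-N-[4-(tert-butoxycarbonylamino)butyl]-5-[(E)-3-[[4-(tert-butoxycarbonylamino)butyl]amino]-3-oxoprop-1-en-1-yl]-2-[4-(oxan-2-yloxy)phenyl]-2,3-dihydro-1-benzofuran-3-carboxamide | CC(C)(C)OC(=O)NCCCCNC(=O)/C=C/c1ccc2c(c1)[C@@H](C(=O)NCCCCNC(=O)OC(C)(C)C)[C@H](c1ccc(OC3CCCCO3)cc1)O2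
F6 | step 4 | (2R,3R)-N-(4-aminobutyl)-5-[(E)-3-[(4-aminobutyl)amino]-3-oxoprop-1-en-1-yl]-2-(4-hydroxyphenyl)-2,3-dihydro-1-benzofuran-3-carboxamide | NCCCCNC(=O)/C=C/c1ccc2c(c1)[C@@H](C(=O)NCCCCN)[C@H](c1ccc(O)cc1)O2
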